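Rings are lettered A–F from the 2,4,6-trihydroxyphenoxy end to the 3,4,5-trihydroxyphenoxy end. In ring C, C-1 carries O–B, C-2 is the only CH, C-3 to C-5 carry OH and C-6 carries O–D.
Enabling feature: C-1, C-6, C-5 and C-4 of ring C are four adjacent oxygen-bearing carbons (a squarate ring), and C-3(O)–C-2(H) is a 1-alkoxyvinyl unit. Ring C therefore maps onto a 4-(1-ethoxyvinyl)cyclobutenone.
Cuts, in order: the 14 O–alkyl bonds; the aryl–O bonds at the doubly oxygen-flanked carbons of rings A and B; C-1–C-2 of ring C; C-3–C-4 (vinyllithium addition); the squarate C-6–O(D) bond; the doubly flanked aryl–O bonds of rings D and E.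
Forward: two copper etherification/Baeyer–Villiger cycles with one bromoaldehyde join F→E→D. The trimer phenol then goes onto methyl squaryl chloride, vinyl addition and O-methylation follow, and thermolysis creates ring C. Two more cycles add B and then A, and one global dealkylation ends the route.
Stereochemistry: the target has no stereogenic element. The only stereocentre of the route (C4 of the cyclobutenone) is made racemic and is erased when ring C aromatises.

Key step: step 9

Remark on the chemistry: the target has no stereocentre and no configurationally stable axis, so the structure given is one achiral species and no enantioselective step is needed.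
Abbreviation: DEF-oxy = 4-[3,5-dimethoxy-4-(3,4,5-trimethoxyphenoxy)phenoxy]-3,5-dimethoxyphenoxy, the aryloxy group of phenol 8.

Step 1
Reactants: 1 3,4,5-trimethoxyphenol; 2 4-bromo-3,5-dimethoxybenzaldehyde
Product: 3 3,5-dimethoxy-4-(3,4,5-trimethoxyphenoxy)benzaldehyde (E–F aldehyde)
Conditions: CuI (10 mol %), picolinic acid (20 mol %), K3PO4, DMSO, 90 °C, Ar
Reagents that add atoms: none
Why: Ullmann-type copper-catalysed diaryl ether synthesis, in which the para-formyl group activates the C–Br bond, the phenol has both ortho positions free, picolinate-ligated copper is the established catalyst for aryl halides with two ortho substituents, and the non-enolisable aldehyde tolerates K3PO4.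

Step 2
Reactants: 3 E–F aldehyde
Product: 5 3,5-dimethoxy-4-(3,4,5-trimethoxyphenoxy)phenol (E–F phenol), via aryl formate 4 (not isolated)
Conditions: mCPBA, CH2Cl2, 0 °C → rt; then K2CO3 (cat.), MeOH, rt
Reagents that add atoms: mCPBA, OOC(=O)c1cccc(Cl)c1
Why: Baeyer–Villiger oxidation of an electron-rich benzaldehyde (the Dakin-type aldehyde-to-phenol exchange known for 3,4,5-trialkoxybenzaldehydes), in which the oxygen-rich aryl group migrates rather than hydride and the aryl formate shields the ring from further oxidation until mild methanolysis frees the phenol.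

Step 3
Reactants: 5 E–F phenol; 2 4-bromo-3,5-dimethoxybenzaldehyde
Product: 6 4-[3,5-dimethoxy-4-(3,4,5-trimethoxyphenoxy)phenoxy]-3,5-dimethoxybenzaldehyde (D–E–F aldehyde)
Conditions: CuI (10 mol %), picolinic acid (20 mol %), K3PO4, DMSO, 90 °C, Ar
Reagents that add atoms: none
Why: Second Ullmann-type etherification with the same bromoaldehyde, and since the nucleophilic OH of 5 again sits between two CH positions the steric demand equals that of step 1.

Step 4
Reactants: 6 D–E–F aldehyde
Product: 8 4-[3,5-dimethoxy-4-(3,4,5-trimethoxyphenoxy)phenoxy]-3,5-dimethoxyphenol (D–E–F phenol), via aryl formate 7 (not isolated)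
Conditions: mCPBA, CH2Cl2, 0 °C → rt; then K2CO3 (cat.), MeOH, rt
Reagents that add atoms: mCPBA, OOC(=O)c1cccc(Cl)c1
Why: Same Baeyer–Villiger/methanolysis pair as in step 2 with a para-aryloxy migrating ring, which places the free OH of the trimer on the unhindered C-1 of ring D.

Step 5
Reactants: 9 squaric acid
Product: 10 3,4-dichlorocyclobut-3-ene-1,2-dione (squaryl dichloride)
Conditions: SOCl2, DMF (cat.), toluene, reflux
Reagents that add atoms: thionyl chloride, ClS(Cl)=O
Why: Chlorodehydroxylation of a vinylogous carboxylic acid through the Vilsmeier-type chloroiminium species formed from SOCl2 and DMF, the standard preparation of squaryl dichloride.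

Step 6
Reactants: 10 squaryl dichloride
Product: 11 3-chloro-4-methoxycyclobut-3-ene-1,2-dione (methyl squaryl chloride)
Conditions: MeOH (1.0 equiv), CH2Cl2, 0 °C → rt
Reagents that add atoms: methanol, CO
Why: Addition–elimination at a vinylogous acid chloride, in which the first methoxy group feeds electron density into the dione and slows the second exchange, so one equivalent of methanol should stop at the ester chloride.

Step 7
Reactants: 8 D–E–F phenol; 11 methyl squaryl chloride
Product: 12 3-(DEF-oxy)-4-methoxycyclobut-3-ene-1,2-dione (aryl methyl squarate)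
Conditions: iPr2NEt, CH2Cl2, −20 °C → rt; anhydrous work-up
Reagents that add atoms: none
Why: Addition–elimination (vinylogous acylation of a phenol) in which chloride leaves far more readily than methoxide, so the C-6–O–D ether is made on an sp2 carbon of a small, strongly electrophilic ring where neither crowding nor the electron richness of the later ring C plays a part.

Step 8
Reactants: 12 aryl methyl squarate; 13 ethyl vinyl ether
Product: 16 (±)-2-(DEF-oxy)-4-(1-ethoxyvinyl)-3,4-dimethoxycyclobut-2-en-1-one, via 1-ethoxyvinyllithium 14 (not isolated), via lithium alkoxide 15 (not isolated)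
Conditions: 13 (excess), t-BuLi, THF, −78 → 0 °C; then 12, THF, −78 °C; then MeOTf, −78 → −20 °C; aq NaHCO3; Et3N-deactivated SiO2
Reagents that add atoms: methyl trifluoromethanesulfonate, COS(=O)(=O)C(F)(F)F
Why: 1,2-Addition of an α-lithiated enol ether to a squarate carbonyl followed by O-methylation of the lithium alkoxide is the usual entry to ring-expansion substrates; attack should go to the carbonyl in vinylogous conjugation with the aryloxy oxygen, a weaker donor than methoxy because its lone pair is shared with ring D, and this carbonyl also lies beside the smaller OMe group, while the new quaternary centre forms as a racemate because nothing in 12 is chiral.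

Step 9
Reactants: 16 (±)-2-(DEF-oxy)-4-(1-ethoxyvinyl)-3,4-dimethoxycyclobut-2-en-1-one
Product: 19 2-(DEF-oxy)-5-ethoxy-3,4-dimethoxyphenol (C–D–E–F phenol), via dienylketene 17 (not isolated), via cyclohexadienone 18 (not isolated)
Conditions: degassed toluene (0.02 M), 110 °C, base-washed glassware, Ar
Reagents that add atoms: none
Why: Heating breaks the C1–C4 σ bond of 16 in a conrotatory 4π electrocyclic opening in which the donor methoxy group on C4 turns outward and the 1-ethoxyvinyl group therefore turns inward, giving the (Z)-dienylketene 17 with its ketene carbon next to the vinyl CH2. A thermal disrotatory 6π electrocyclisation then joins the ketene carbon (C-1 of ring C) to that CH2 (C-2), closing the six-membered carbocycle as 2,4-cyclohexadienone 18, and enolisation of its CH2–C=O unit gives phenol 19 irreversibly. The closest known reaction is the Moore-type ring expansion of squarate-derived 4-alkenyl-4-oxycyclobutenones to hydroquinones and their monoethers. No stereocentre is formed, and the racemic centre of 16 becomes the planar C-4. The step needs torquoselectivity, which the oxygen substituent on C4 secures, and it needs the ketene to choose the enol ether terminus over ring D or stray nucleophiles, which the six-centre intramolecular geometry, high dilution and a dry, acid-free medium should secure. The substitution pattern needs no further control, because every ring-C oxygen already sits on its carbon in 16 and only O-1 emerges as a free hydroxyl.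

Step 10
Reactants: 19 C–D–E–F phenol; 2 4-bromo-3,5-dimethoxybenzaldehyde
Product: 20 4-[2-(DEF-oxy)-5-ethoxy-3,4-dimethoxyphenoxy]-3,5-dimethoxybenzaldehyde (B–F aldehyde)
Conditions: CuI (20 mol %), picolinic acid (40 mol %), K3PO4, DMSO, 100 °C, rigorously O2-free
Reagents that add atoms: none
Why: Ullmann-type etherification as rehearsed in steps 1 and 3, in which the only free OH of 19 keeps one open ortho position (C-2–H), the para-formyl group activates the bromide, and exclusion of oxygen protects the hydroquinone-monoether-like phenoxide.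

Step 11
Reactants: 20 B–F aldehyde
Product: 22 4-[2-(DEF-oxy)-5-ethoxy-3,4-dimethoxyphenoxy]-3,5-dimethoxyphenol (B–F phenol), via aryl formate 21 (not isolated)
Conditions: mCPBA, CH2Cl2, 0 °C → rt; then K2CO3 (cat.), MeOH, rt
Reagents that add atoms: mCPBA, OOC(=O)c1cccc(Cl)c1
Why: Baeyer–Villiger oxidation and formate methanolysis as in steps 2 and 4, with no free phenol present during the oxidation and a fully etherified ring C that reacts with peracid far more slowly than the aldehyde.

Step 12
Reactants: 22 B–F phenol; 2 4-bromo-3,5-dimethoxybenzaldehyde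
Product: 23 4-{4-[2-(DEF-oxy)-5-ethoxy-3,4-dimethoxyphenoxy]-3,5-dimethoxyphenoxy}-3,5-dimethoxybenzaldehyde (A–F aldehyde)
Conditions: CuI (10 mol %), picolinic acid (20 mol %), K3PO4, DMSO, 90 °C, Ar
Reagents that add atoms: none
Why: Ullmann-type etherification in which the OH of 22 lies between two CH positions of ring B, so the coupling has the steric profile of steps 1 and 3.

Step 13
Reactants: 23 A–F aldehyde
Product: 25 4-{4-[2-(DEF-oxy)-5-ethoxy-3,4-dimethoxyphenoxy]-3,5-dimethoxyphenoxy}-3,5-dimethoxyphenol (A–F phenol), via aryl formate 24 (not isolated)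
Conditions: mCPBA, CH2Cl2, 0 °C → rt; then K2CO3 (cat.), MeOH, rt
Reagents that add atoms: mCPBA, OOC(=O)c1cccc(Cl)c1
Why: Baeyer–Villiger oxidation and methanolysis as before, which turns the formyl carbon of ring A into its para hydroxyl and completes the 2,4,6-trioxygenated terminus.

Step 14
Reactants: 25 A–F phenol
Product: 26 CNP0270681.0, the A–F hexamer with all fifteen hydroxyl groups free
Conditions: BBr3 (excess), CH2Cl2, −78 °C → rt, Ar; then H2O, 0 °C; degassed solvents for isolation
Reagents that add atoms: none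
Why: Lewis-acid ether cleavage with BBr3, in which boron binds each alkyl aryl ether oxygen and bromide removes the methyl or ethyl group by SN2, while the five diaryl ether links offer no sp3 carbon and survive.

Compound list
1 | 3,4,5-trimethoxyphenol | COc1cc(O)cc(OC)c1OC | starting material
2 | 4-bromo-3,5-dimethoxybenzaldehyde | COc1cc(C=O)cc(OC)c1Br | starting material
3 | 3,5-dimethoxy-4-(3,4,5-trimethoxyphenoxy)benzaldehyde | O=Cc1cc(OC)c(Oc2cc(OC)c(OC)c(OC)c2)c(OC)c1 | intermediate
4 | 3,5-dimethoxy-4-(3,4,5-trimethoxyphenoxy)phenyl formate (not isolated) | O=COc1cc(OC)c(Oc2cc(OC)c(OC)c(OC)c2)c(OC)c1 | intermediate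
5 | 3,5-dimethoxy-4-(3,4,5-trimethoxyphenoxy)phenol | Oc1cc(OC)c(Oc2cc(OC)c(OC)c(OC)c2)c(OC)c1 | intermediate
6 | 4-[3,5-dimethoxy-4-(3,4,5-trimethoxyphenoxy)phenoxy]-3,5-dimethoxybenzaldehyde | O=Cc1cc(OC)c(Oc2cc(OC)c(Oc3cc(OC)c(OC)c(OC)c3)c(OC)c2)c(OC)c1 | intermediate
7 | formate ester of 8 (not isolated) | O=COc1cc(OC)c(Oc2cc(OC)c(Oc3cc(OC)c(OC)c(OC)c3)c(OC)c2)c(OC)c1 | intermediate
8 | 4-[3,5-dimethoxy-4-(3,4,5-trimethoxyphenoxy)phenoxy]-3,5-dimethoxyphenol (D–E–F phenol) | Oc1cc(OC)c(Oc2cc(OC)c(Oc3cc(OC)c(OC)c(OC)c3)c(OC)c2)c(OC)c1 | intermediate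
9 | squaric acid | OC1=C(O)C(=O)C1=O | starting material
10 | 3,4-dichlorocyclobut-3-ene-1,2-dione | ClC1=C(Cl)C(=O)C1=O | intermediate
11 | 3-chloro-4-methoxycyclobut-3-ene-1,2-dione | COC1=C(Cl)C(=O)C1=O | intermediate
12 | 3-(DEF-oxy)-4-methoxycyclobut-3-ene-1,2-dione | COC1=C(Oc2cc(OC)c(Oc3cc(OC)c(Oc4cc(OC)c(OC)c(OC)c4)c(OC)c3)c(OC)c2)C(=O)C1=O | intermediate
13 | ethyl vinyl ether | C=COCC | starting material
14 | 1-ethoxyvinyllithium (not isolated) | [Li]C(=C)OCC | intermediate
15 | lithium alkoxide of the 1,2-adduct, racemic, one enantiomer drawn (not isolated) | C=C(OCC)[C@]1(O[Li])C(=O)C(Oc2cc(OC)c(Oc3cc(OC)c(Oc4cc(OC)c(OC)c(OC)c4)c(OC)c3)c(OC)c2)=C1OC | intermediate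
16 | (±)-2-(DEF-oxy)-4-(1-ethoxyvinyl)-3,4-dimethoxycyclobut-2-en-1-one, one enantiomer drawn | C=C(OCC)[C@]1(OC)C(=O)C(Oc2cc(OC)c(Oc3cc(OC)c(Oc4cc(OC)c(OC)c(OC)c4)c(OC)c3)c(OC)c2)=C1OC | intermediate
17 | (Z)-2-(DEF-oxy)-5-ethoxy-3,4-dimethoxyhexa-1,3,5-trien-1-one, the dienylketene (not isolated) | O=C=C(Oc1cc(OC)c(Oc2cc(OC)c(Oc3cc(OC)c(OC)c(OC)c3)c(OC)c2)c(OC)c1)/C(OC)=C(/OC)C(=C)OCC | intermediate
18 | 2-(DEF-oxy)-5-ethoxy-3,4-dimethoxycyclohexa-2,4-dien-1-one (not isolated) | O=C1CC(OCC)=C(OC)C(OC)=C1Oc2cc(OC)c(Oc3cc(OC)c(Oc4cc(OC)c(OC)c(OC)c4)c(OC)c3)c(OC)c2 | intermediate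
19 | 2-(DEF-oxy)-5-ethoxy-3,4-dimethoxyphenol (C–D–E–F phenol) | Oc1cc(OCC)c(OC)c(OC)c1Oc2cc(OC)c(Oc3cc(OC)c(Oc4cc(OC)c(OC)c(OC)c4)c(OC)c3)c(OC)c2 | intermediate
20 | 4-[2-(DEF-oxy)-5-ethoxy-3,4-dimethoxyphenoxy]-3,5-dimethoxybenzaldehyde | O=Cc1cc(OC)c(Oc2cc(OCC)c(OC)c(OC)c2Oc3cc(OC)c(Oc4cc(OC)c(Oc5cc(OC)c(OC)c(OC)c5)c(OC)c4)c(OC)c3)c(OC)c1 | intermediate
21 | formate ester of 22 (not isolated) | O=COc1cc(OC)c(Oc2cc(OCC)c(OC)c(OC)c2Oc3cc(OC)c(Oc4cc(OC)c(Oc5cc(OC)c(OC)c(OC)c5)c(OC)c4)c(OC)c3)c(OC)c1 | intermediate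
22 | 4-[2-(DEF-oxy)-5-ethoxy-3,4-dimethoxyphenoxy]-3,5-dimethoxyphenol | Oc1cc(OC)c(Oc2cc(OCC)c(OC)c(OC)c2Oc3cc(OC)c(Oc4cc(OC)c(Oc5cc(OC)c(OC)c(OC)c5)c(OC)c4)c(OC)c3)c(OC)c1 | intermediate
23 | 4-{4-[2-(DEF-oxy)-5-ethoxy-3,4-dimethoxyphenoxy]-3,5-dimethoxyphenoxy}-3,5-dimethoxybenzaldehyde | O=Cc1cc(OC)c(Oc2cc(OC)c(Oc3cc(OCC)c(OC)c(OC)c3Oc4cc(OC)c(Oc5cc(OC)c(Oc6cc(OC)c(OC)c(OC)c6)c(OC)c5)c(OC)c4)c(OC)c2)c(OC)c1 | intermediate
24 | formate ester of 25 (not isolated) | O=COc1cc(OC)c(Oc2cc(OC)c(Oc3cc(OCC)c(OC)c(OC)c3Oc4cc(OC)c(Oc5cc(OC)c(Oc6cc(OC)c(OC)c(OC)c6)c(OC)c5)c(OC)c4)c(OC)c2)c(OC)c1 | intermediate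
25 | 4-{4-[2-(DEF-oxy)-5-ethoxy-3,4-dimethoxyphenoxy]-3,5-dimethoxyphenoxy}-3,5-dimethoxyphenol | Oc1cc(OC)c(Oc2cc(OC)c(Oc3cc(OCC)c(OC)c(OC)c3Oc4cc(OC)c(Oc5cc(OC)c(Oc6cc(OC)c(OC)c(OC)c6)c(OC)c5)c(OC)c4)c(OC)c2)c(OC)c1 | intermediate
26 | CNP0270681.0 (achiral) | Oc1cc(O)c(Oc2cc(O)c(Oc3cc(O)c(O)c(O)c3Oc3cc(O)c(Oc4cc(O)c(Oc5cc(O)c(O)c(O)c5)c(O)c4)c(O)c3)c(O)c2)c(O)c1 | target

Total step count: 14. Longest linear sequence: 12 (steps 1–4 and 7–14); steps 5 and 6 form the side branch.

Steps most likely to fail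

Step 8. The vinyllithium may discriminate poorly between the two carbonyl groups of 12, or it may add in conjugate fashion with expulsion of the aryloxide. The fallback sets out from 8 and 10 and returns at 16, and it removes the choice between carbonyls by symmetry.
- Two equivalents of 8 are joined to squaryl dichloride 10 (iPr2NEt, CH2Cl2) to give the symmetrical diester 3,4-bis(DEF-oxy)cyclobut-3-ene-1,2-dione F1.
- Reagent 14 adds to either of its equivalent carbonyls to give the racemic lithium alkoxide adduct F2. MeOTf converts this into (±)-2,3-bis(DEF-oxy)-4-(1-ethoxyvinyl)-4-methoxycyclobut-2-en-1-one F3.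
- In F3 only the aryloxy group on C3 is the β-substituent of a vinylogous ester. One equivalent of NaOMe in MeOH–THF at low temperature should therefore exchange it by addition–elimination, leave the α-aryloxy group on C2 untouched and deliver 16. The released equivalent of 8 is recovered.

Step 10. C–O bond formation may be slow, because the bromide is flanked by two methoxy groups and the phenoxide carries a bulky ortho aryloxy group. Protodebromination and oxidative decay of the phenoxide could then overtake the coupling. The fallback sets out from 19 and returns at 20. It makes the ether first, without copper, at a much more electrophilic carbon, and brings in the flanking methoxy groups afterwards.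
- Phenol 19 and purchased 3,5-dibromo-4-fluorobenzaldehyde (K2CO3, DMF, 60 °C) should undergo uncatalysed SNAr, as used for thyromimetic ethers, to give 3,5-dibromo-4-[2-(DEF-oxy)-5-ethoxy-3,4-dimethoxyphenoxy]benzaldehyde F4.
- Trimethyl orthoformate with catalytic TsOH in MeOH masks the aldehyde as the dibromo dimethyl acetal F5. The ether is then no longer activated toward cleavage by methoxide.
- Copper-catalysed methoxylation (NaOMe, CuBr, DMF–MeOH, 110 °C), of the kind that turns bromophenol aldehydes into syringaldehyde, gives the dimethoxy dimethyl acetal F6.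
- Dilute aqueous acid in THF releases 20.

Step 14. Cleavage of the flanked ethers may remain incomplete, and the pyrogallol-type rings may be lost to air oxidation during aqueous isolation. The fallback sets out from 25 and returns at 26, and it isolates a protected derivative in place of the free polyphenol.
- After BBr3 treatment and quench, the crude material is kept under argon. It is subjected directly to reductive peracetylation (Zn dust, Ac2O, pyridine), which also returns any quinone to the phenol level, and gives the pentadecaacetate of the hexamer F7.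
- This stable compound is purified by chromatography. Congeners that still hold an alkyl group are separated and sent through the cleavage again.
- Zemplén deacetylation (NaOMe cat., degassed MeOH, 0 °C, then acidic resin) should release 26 under oxygen-free, nearly neutral conditions.

Further compounds
F1 | step 8 | 3,4-bis(DEF-oxy)cyclobut-3-ene-1,2-dione | O=C1C(=O)C(Oc2cc(OC)c(Oc3cc(OC)c(Oc4cc(OC)c(OC)c(OC)c4)c(OC)c3)c(OC)c2)=C1Oc5cc(OC)c(Oc6cc(OC)c(Oc7cc(OC)c(OC)c(OC)c7)c(OC)c6)c(OC)c5
F2 | step 8 | lithium alkoxide adduct of F1 and 14, racemic, one enantiomer drawn | C=C(OCC)[C@]1(O[Li])C(=O)C(Oc2cc(OC)c(Oc3cc(OC)c(Oc4cc(OC)c(OC)c(OC)c4)c(OC)c3)c(OC)c2)=C1Oc5cc(OC)c(Oc6cc(OC)c(Oc7cc(OC)c(OC)c(OC)c7)c(OC)c6)c(OC)c5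
F3 | step 8 | (±)-2,3-bis(DEF-oxy)-4-(1-ethoxyvinyl)-4-methoxycyclobut-2-en-1-one, one enantiomer drawn | C=C(OCC)[C@]1(OC)C(=O)C(Oc2cc(OC)c(Oc3cc(OC)c(Oc4cc(OC)c(OC)c(OC)c4)c(OC)c3)c(OC)c2)=C1Oc5cc(OC)c(Oc6cc(OC)c(Oc7cc(OC)c(OC)c(OC)c7)c(OC)c6)c(OC)c5
F4 | step 10 | 3,5-dibromo-4-[2-(DEF-oxy)-5-ethoxy-3,4-dimethoxyphenoxy]benzaldehyde | O=Cc1cc(Br)c(Oc2cc(OCC)c(OC)c(OC)c2Oc3cc(OC)c(Oc4cc(OC)c(Oc5cc(OC)c(OC)c(OC)c5)c(OC)c4)c(OC)c3)c(Br)c1
F5 | step 10 | dimethyl acetal of F4 | COC(OC)c1cc(Br)c(Oc2cc(OCC)c(OC)c(OC)c2Oc3cc(OC)c(Oc4cc(OC)c(Oc5cc(OC)c(OC)c(OC)c5)c(OC)c4)c(OC)c3)c(Br)c1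
F6 | step 10 | dimethyl acetal of 20 | COC(OC)c1cc(OC)c(Oc2cc(OCC)c(OC)c(OC)c2Oc3cc(OC)c(Oc4cc(OC)c(Oc5cc(OC)c(OC)c(OC)c5)c(OC)c4)c(OC)c3)c(OC)c1
F7 | step 14 | pentadecaacetate of 26 | CC(=O)Oc1cc(OC(C)=O)c(Oc2cc(OC(C)=O)c(Oc3cc(OC(C)=O)c(OC(C)=O)c(OC(C)=O)c3Oc4cc(OC(C)=O)c(Oc5cc(OC(C)=O)c(Oc6cc(OC(C)=O)c(OC(C)=O)c(OC(C)=O)c6)c(OC(C)=O)c5)c(OC(C)=O)c4)c(OC(C)=O)c2)c(OC(C)=O)c1
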